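## Retrosynthetic overview

1. Ring C is formed last: C2–O bond by a (2S)-selective 6-endo oxa-Michael closure of the free 2'-hydroxychalcone 27. Rings A and B are never built; both come from resorcinol.
2. Chalcone 27 ⇒ Claisen–Schmidt union of the ring A acetophenone 20 and the ring B aldehyde 24 (from resorcinol by formylation, selective MOM protection and methylation).
3. Acetophenone 20 ⇒ ortho-lithiation and acylation of the lavandulyl arene 16.
4. Key disconnection: the lavandulyl group of 16 is assembled on boron by three 1,2-shifts of carbon from boron to carbon. These are aryl to CH2 (Matteson), benzyl to the vinyl carbon (enantioselective conjunctive coupling, sets the R centre) and secondary alkyl to isopropenyl (Zweifel, retention).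
5. All carbon comes from resorcinol, C1–C4 organometallics or halides, DMF, MeI and N-methoxy-N-methylacetamide.

Assumption: in step 3 the (Sp,Sp) ligand is taken to give the (R)-boronate, as I recall the reported stereochemical model for this coupling; if the sense proves opposite, the commercial (Rp,Rp) antipode is used.

## Route

Step 1
Reactants: 1 resorcinol
Product: 2 1,3-bis(methoxymethoxy)benzene
Conditions: NaH, MOMCl, DMF, 0 °C → rt
Reagents that add atoms: chloromethyl methyl ether, COCCl
Why: Williamson-type O-alkylation of both phenoxides; the two MOM ethers later act as cooperative ortho-directing groups and come off under mild acid.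

Step 2
Reactants: 2 1,3-bis(methoxymethoxy)benzene
Product: 7 2-[2,6-bis(methoxymethoxy)benzyl]-4,4,5,5-tetramethyl-1,3,2-dioxaborolane, via aryllithium 3 (not isolated), via isopropoxyborate 4 (not isolated), via arylboronate 5 (not isolated), via chloromethylborate 6 (not isolated)
Conditions: n-BuLi, THF, 0 °C; i-PrOBpin, −78 °C → rt; TMSCl (1.0 equiv); BrCH2Cl then n-BuLi, −78 °C → rt
Reagents that add atoms: 2-isopropoxy-4,4,5,5-tetramethyl-1,3,2-dioxaborolane, CC(C)OB1OC(C)(C)C(C)(C)O1; bromochloromethane, ClCBr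
Why: Directed ortho-metalation between the two MOM ethers, borylation, then Matteson homologation in which the aryl group shifts 1,2 from boron to the chloromethyl carbon with loss of chloride; it is telescoped because the di-ortho-alkoxy arylboronate 5 protodeboronates easily on isolation.

Step 3
Reactants: 7 2-[2,6-bis(methoxymethoxy)benzyl]-4,4,5,5-tetramethyl-1,3,2-dioxaborolane; 8 vinylmagnesium bromide; 9 1-bromo-2-methylprop-1-ene
Product: 11 2-[(2R)-1-[2,6-bis(methoxymethoxy)phenyl]-5-methylhex-4-en-2-yl]-4,4,5,5-tetramethyl-1,3,2-dioxaborolane, via vinylborate 10 (not isolated)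
Conditions: 8, THF, 0 °C → rt; then NaOTf, Pd(OAc)2 (2 mol %), (Sp,Sp)-1,1'-bis[bis(4-methoxy-3,5-dimethylphenyl)phosphino]-2,2'-bis[(R)-α-(dimethylamino)benzyl]ferrocene (2.4 mol %), 9, THF, 60 °C
Reagents that add atoms: none
Why: Conjunctive cross-coupling (1,2-metallate shift): the alkenylpalladium cation (divalent palladium) binds the boron-bound vinyl group, the benzyl group shifts 1,2 from boron to the adjacent carbon anti to palladium, and reductive elimination forms the CH2–CH=CMe2 bond; the chiral bisphosphine selects one vinyl face and so sets the (R) centre.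

Step 4
Reactants: 11 2-[(2R)-1-[2,6-bis(methoxymethoxy)phenyl]-5-methylhex-4-en-2-yl]-4,4,5,5-tetramethyl-1,3,2-dioxaborolane; 12 2-bromopropene
Product: 16 1,3-bis(methoxymethoxy)-2-[(2R)-5-methyl-2-(prop-1-en-2-yl)hex-4-en-1-yl]benzene, via isopropenyllithium 13 (not isolated), via isopropenylborate 14 (not isolated), via iodoalkylboronate 15 (not isolated)
Conditions: 12, t-BuLi (2 equiv), THF/Et2O, −78 °C; 11, −78 °C; I2, MeOH, −78 °C; NaOMe, MeOH, −78 °C → rt
Reagents that add atoms: none
Why: Zweifel olefination: iodine activates the isopropenyl group of the borate, the secondary alkyl group shifts 1,2 from boron to carbon with retention at the migrating stereocentre, and methoxide-induced anti elimination of boron and iodide leaves the isopropenyl group, so the (R) centre is carried over unchanged.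

Step 5
Reactants: 16 1,3-bis(methoxymethoxy)-2-[(2R)-5-methyl-2-(prop-1-en-2-yl)hex-4-en-1-yl]benzene; 17 N-methoxy-N-methylacetamide
Product: 20 1-[2,4-bis(methoxymethoxy)-3-[(2R)-5-methyl-2-(prop-1-en-2-yl)hex-4-en-1-yl]phenyl]ethan-1-one, via aryllithium 18 (not isolated), via hemiaminal 19 (not isolated)
Conditions: n-BuLi, TMEDA, THF, 0 °C; inverse addition to 17, −78 → 0 °C; sat. aq NH4Cl
Reagents that add atoms: none
Why: Directed ortho-metalation next to a MOM ether (the two free ortho sites give the same constitution) followed by Weinreb ketone synthesis, in which the chelated tetrahedral intermediate prevents over-addition; no stereocentre is touched.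

Step 6
Reactants: 1 resorcinol
Product: 22 2,4-dihydroxybenzaldehyde, via iminium chloride 21 (not isolated)
Conditions: POCl3, DMF, MeCN, −15 °C → rt; then H2O, 50 °C
Reagents that add atoms: N,N-dimethylformamide, CN(C)C=O; water, O
Why: Vilsmeier–Haack formylation at C4, the position para to one hydroxyl and ortho to the other and less hindered than C2, then hydrolysis of the iminium salt.

Step 7
Reactants: 22 2,4-dihydroxybenzaldehyde
Product: 24 2-methoxy-4-(methoxymethoxy)benzaldehyde, via monoether 23 (not isolated)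
Conditions: MOMCl (1.05 equiv), K2CO3, acetone, 0 °C → rt; then MeI, reflux
Reagents that add atoms: chloromethyl methyl ether, COCCl; iodomethane, CI
Why: Two Williamson etherifications in one pot: the hydrogen-bonded 2-OH is inert at room temperature so MOMCl takes only the 4-OH, and the chelated 2-OH is then methylated under forcing conditions.

Step 8
Reactants: 20 1-[2,4-bis(methoxymethoxy)-3-[(2R)-5-methyl-2-(prop-1-en-2-yl)hex-4-en-1-yl]phenyl]ethan-1-one; 24 2-methoxy-4-(methoxymethoxy)benzaldehyde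
Product: 26 (E)-1-[2,4-bis(methoxymethoxy)-3-[(2R)-5-methyl-2-(prop-1-en-2-yl)hex-4-en-1-yl]phenyl]-3-[2-methoxy-4-(methoxymethoxy)phenyl]prop-2-en-1-one, via aldol adduct 25 (not isolated)
Conditions: KOH, EtOH/H2O, rt
Reagents that add atoms: none
Why: Claisen–Schmidt condensation (aldol addition then E1cB dehydration) gives the (E)-enone; MOM ethers are base-stable and the lavandulyl centre is not acidic.

Step 9
Reactants: 26 (E)-1-[2,4-bis(methoxymethoxy)-3-[(2R)-5-methyl-2-(prop-1-en-2-yl)hex-4-en-1-yl]phenyl]-3-[2-methoxy-4-(methoxymethoxy)phenyl]prop-2-en-1-one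
Product: 27 (E)-1-[2,4-dihydroxy-3-[(2R)-5-methyl-2-(prop-1-en-2-yl)hex-4-en-1-yl]phenyl]-3-(4-hydroxy-2-methoxyphenyl)prop-2-en-1-one
Conditions: 3 M aq HCl, MeOH, rt
Reagents that add atoms: none
Why: Acid-catalysed acetal methanolysis removes all three MOM groups; dilute acid at room temperature is chosen to spare the two alkenes and to avoid acid-driven, non-selective closure of the chalcone.

Step 10
Reactants: 27 (E)-1-[2,4-dihydroxy-3-[(2R)-5-methyl-2-(prop-1-en-2-yl)hex-4-en-1-yl]phenyl]-3-(4-hydroxy-2-methoxyphenyl)prop-2-en-1-one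
Product: 28 Alopecurone G, (2S)-7-hydroxy-2-(4-hydroxy-2-methoxyphenyl)-8-[(2R)-5-methyl-2-(prop-1-en-2-yl)hex-4-en-1-yl]-2,3-dihydro-4H-chromen-4-one
Conditions: recombinant Medicago sativa chalcone isomerase (type 2 enzyme that accepts 6'-deoxychalcones), 50 mM potassium phosphate pH 7.5, 10% v/v DMSO, 25 °C, N2
Reagents that add atoms: none
Why: Proposed new method: enzymatic oxa-Michael cyclisation of a 3'-C-alkylated, ring B ortho-methoxylated 6'-deoxychalcone, a substrate class that to my knowledge has not been shown for this enzyme; the active site holds the enone, the 2'-phenoxide adds to C-β on the face that gives (2S) while a hydrogen-bond network stabilises the enolate, the C10 chain next to the 4'-OH is expected to sit at the open mouth of the cleft, and background closure of 6'-deoxychalcones at pH 7.5 is very slow, so C2 is set under kinetic control without erosion; the closest known reaction is the chalcone-isomerase conversion of isoliquiritigenin into (2S)-liquiritigenin.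

## Compound list

1 | resorcinol | Oc1cccc(O)c1 | starting material
2 | 1,3-bis(methoxymethoxy)benzene | COCOc1cccc(OCOC)c1 | intermediate
3 | 2,6-bis(methoxymethoxy)phenyllithium | [Li]c1c(OCOC)cccc1OCOC | intermediate
4 | lithium [2,6-bis(methoxymethoxy)phenyl](isopropoxy)(pinacolato)borate | [Li+].CC(C)O[B-]1(c2c(OCOC)cccc2OCOC)OC(C)(C)C(C)(C)O1 | intermediate
5 | 2-[2,6-bis(methoxymethoxy)phenyl]-4,4,5,5-tetramethyl-1,3,2-dioxaborolane | COCOc1cccc(OCOC)c1B1OC(C)(C)C(C)(C)O1 | intermediate
6 | lithium [2,6-bis(methoxymethoxy)phenyl](chloromethyl)(pinacolato)borate | [Li+].ClC[B-]1(c2c(OCOC)cccc2OCOC)OC(C)(C)C(C)(C)O1 | intermediate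
7 | 2-[2,6-bis(methoxymethoxy)benzyl]-4,4,5,5-tetramethyl-1,3,2-dioxaborolane | COCOc1cccc(OCOC)c1CB1OC(C)(C)C(C)(C)O1 | intermediate
8 | vinylmagnesium bromide | C=C[Mg]Br | starting material
9 | 1-bromo-2-methylprop-1-ene | CC(C)=CBr | starting material
10 | bromomagnesium [2,6-bis(methoxymethoxy)benzyl](vinyl)(pinacolato)borate | C=C[B-]1(Cc2c(OCOC)cccc2OCOC)OC(C)(C)C(C)(C)O1.[Mg+]Br | intermediate
11 | 2-[(2R)-1-[2,6-bis(methoxymethoxy)phenyl]-5-methylhex-4-en-2-yl]-4,4,5,5-tetramethyl-1,3,2-dioxaborolane | CC1(C)OB(OC1(C)C)[C@H](CC=C(C)C)Cc1c(OCOC)cccc1OCOC | intermediate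
12 | 2-bromopropene | C=C(C)Br | starting material
13 | isopropenyllithium | C=C(C)[Li] | intermediate
14 | lithium [(2R)-1-[2,6-bis(methoxymethoxy)phenyl]-5-methylhex-4-en-2-yl](isopropenyl)(pinacolato)borate | [Li+].C=C(C)[B-]1(OC(C)(C)C(C)(C)O1)[C@H](CC=C(C)C)Cc1c(OCOC)cccc1OCOC | intermediate
15 | 2-[(3R)-3-[2,6-bis(methoxymethoxy)benzyl]-1-iodo-2,6-dimethylhept-5-en-2-yl]-4,4,5,5-tetramethyl-1,3,2-dioxaborolane (mixture at C2) | ICC(C)(B1OC(C)(C)C(C)(C)O1)[C@H](CC=C(C)C)Cc1c(OCOC)cccc1OCOC | intermediate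
16 | 1,3-bis(methoxymethoxy)-2-[(2R)-5-methyl-2-(prop-1-en-2-yl)hex-4-en-1-yl]benzene | C=C(C)[C@H](CC=C(C)C)Cc1c(OCOC)cccc1OCOC | intermediate
17 | N-methoxy-N-methylacetamide | CC(=O)N(C)OC | starting material
18 | 2,4-bis(methoxymethoxy)-3-[(2R)-5-methyl-2-(prop-1-en-2-yl)hex-4-en-1-yl]phenyllithium | C=C(C)[C@H](CC=C(C)C)Cc1c(OCOC)ccc([Li])c1OCOC | intermediate
19 | lithium 1-[2,4-bis(methoxymethoxy)-3-[(2R)-5-methyl-2-(prop-1-en-2-yl)hex-4-en-1-yl]phenyl]-1-[methoxy(methyl)amino]ethan-1-olate | C=C(C)[C@H](CC=C(C)C)Cc1c(OCOC)ccc(C(C)(O[Li])N(C)OC)c1OCOC | intermediate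
20 | 1-[2,4-bis(methoxymethoxy)-3-[(2R)-5-methyl-2-(prop-1-en-2-yl)hex-4-en-1-yl]phenyl]ethan-1-one | C=C(C)[C@H](CC=C(C)C)Cc1c(OCOC)ccc(C(C)=O)c1OCOC | intermediate
21 | (2,4-dihydroxybenzylidene)dimethylammonium chloride | C[N+](C)=Cc1ccc(O)cc1O.[Cl-] | intermediate
22 | 2,4-dihydroxybenzaldehyde | O=Cc1ccc(O)cc1O | intermediate
23 | 2-hydroxy-4-(methoxymethoxy)benzaldehyde | COCOc1ccc(C=O)c(O)c1 | intermediate
24 | 2-methoxy-4-(methoxymethoxy)benzaldehyde | COCOc1ccc(C=O)c(OC)c1 | intermediate
25 | 1-[2,4-bis(methoxymethoxy)-3-[(2R)-5-methyl-2-(prop-1-en-2-yl)hex-4-en-1-yl]phenyl]-3-hydroxy-3-[2-methoxy-4-(methoxymethoxy)phenyl]propan-1-one (mixture at C3) | C=C(C)[C@H](CC=C(C)C)Cc1c(OCOC)ccc(C(=O)CC(O)c2ccc(OCOC)cc2OC)c1OCOC | intermediate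
26 | (E)-1-[2,4-bis(methoxymethoxy)-3-[(2R)-5-methyl-2-(prop-1-en-2-yl)hex-4-en-1-yl]phenyl]-3-[2-methoxy-4-(methoxymethoxy)phenyl]prop-2-en-1-one | C=C(C)[C@H](CC=C(C)C)Cc1c(OCOC)ccc(C(=O)/C=C/c2ccc(OCOC)cc2OC)c1OCOC | intermediate
27 | (E)-1-[2,4-dihydroxy-3-[(2R)-5-methyl-2-(prop-1-en-2-yl)hex-4-en-1-yl]phenyl]-3-(4-hydroxy-2-methoxyphenyl)prop-2-en-1-one | C=C(C)[C@H](CC=C(C)C)Cc1c(O)ccc(C(=O)/C=C/c2ccc(O)cc2OC)c1O | intermediate
28 | Alopecurone G, (2S)-7-hydroxy-2-(4-hydroxy-2-methoxyphenyl)-8-[(2R)-5-methyl-2-(prop-1-en-2-yl)hex-4-en-1-yl]-2,3-dihydro-4H-chromen-4-one | C=C(C)[C@H](CC=C(C)C)Cc1c(O)ccc2c1O[C@H](c1ccc(O)cc1OC)CC2=O | target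

## Step count and risks

Total steps: 10 (steps 1–5 for the ring A arm, 6–7 for the ring B arm, 8–10 for the endgame).
Longest linear sequence: 8 steps (1, 2, 3, 4, 5, 8, 9, 10).

Steps most likely to fail:

**Step 10 (the proposed new step).** The enzyme may not accept a chalcone carrying a C10 chain beside the reacting phenol and an ortho-methoxy group on ring B. Fallback with known chemistry: the route sets out from 27, which is cyclised without stereocontrol (NaOAc, EtOH, reflux) to a roughly 1:1 mixture of 28 and its C2 epimer (2R)-7-hydroxy-2-(4-hydroxy-2-methoxyphenyl)-8-[(2R)-5-methyl-2-(prop-1-en-2-yl)hex-4-en-1-yl]-2,3-dihydro-4H-chromen-4-one F6. Because the lavandulyl centre is fixed, the two are diastereomers and are separated by preparative HPLC. F6 is reopened to 27 with dilute KOH in MeOH and recycled, and the route comes back at 28.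

**Step 3.** The hindered di-ortho-alkoxybenzyl boronate may transfer its benzyl group directly to palladium or give low enantioselectivity, and the facial sense rests on the assumption above. Fallback by reagent-controlled lithiation–borylation, which sets out from 7:
- 4-methylpent-3-en-1-ol F1 is carbamoylated (N,N-diisopropylcarbamoyl chloride, NaH, THF) to 4-methylpent-3-en-1-yl N,N-diisopropylcarbamate F2.
- s-BuLi and (−)-sparteine (Et2O, −78 °C) remove the pro-S proton to give (S)-1-lithio-4-methylpent-3-en-1-yl N,N-diisopropylcarbamate F3.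
- 7 is added and captures F3 with retention to give the lithium boronate complex F4.
- MgBr2·OEt2 at reflux triggers the 1,2-shift of the benzyl group with inversion at carbon and loss of the carbamate, and the route comes back at 11 with the (R) configuration.

This costs one more step.

**Step 9.** Protic acid can add the free phenols across the isopropenyl or prenyl alkene (chroman formation) or start non-selective closure of the chalcone. Fallback by non-protic transprotection, which sets out from 26: TMSOTf and 2,2'-bipyridyl (CH2Cl2, 0 °C) convert the three aryl MOM ethers into the silyl ether (E)-1-[2,4-bis(trimethylsilyloxy)-3-[(2R)-5-methyl-2-(prop-1-en-2-yl)hex-4-en-1-yl]phenyl]-3-[2-methoxy-4-(trimethylsilyloxy)phenyl]prop-2-en-1-one F5. F5 is hydrolysed with water in MeOH at 0 °C, and the route comes back at 27.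

## Further compounds

F1 | step 3 | 4-methylpent-3-en-1-ol | CC(C)=CCCO
F2 | step 3 | 4-methylpent-3-en-1-yl N,N-diisopropylcarbamate | CC(C)=CCCOC(=O)N(C(C)C)C(C)C
F3 | step 3 | (S)-1-lithio-4-methylpent-3-en-1-yl N,N-diisopropylcarbamate (sparteine complex, not isolated) | [Li][C@H](OC(=O)N(C(C)C)C(C)C)CC=C(C)C
F4 | step 3 | lithium [2,6-bis(methoxymethoxy)benzyl][(1S)-1-(N,N-diisopropylcarbamoyloxy)-4-methylpent-3-en-1-yl](pinacolato)borate (not isolated) | [Li+].CC1(C)O[B-](Cc2c(OCOC)cccc2OCOC)(OC1(C)C)[C@H](OC(=O)N(C(C)C)C(C)C)CC=C(C)C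
F5 | step 9 | (E)-1-[2,4-bis(trimethylsilyloxy)-3-[(2R)-5-methyl-2-(prop-1-en-2-yl)hex-4-en-1-yl]phenyl]-3-[2-methoxy-4-(trimethylsilyloxy)phenyl]prop-2-en-1-one | C=C(C)[C@H](CC=C(C)C)Cc1c(O[Si](C)(C)C)ccc(C(=O)/C=C/c2ccc(O[Si](C)(C)C)cc2OC)c1O[Si](C)(C)C
F6 | step 10 | (2R)-7-hydroxy-2-(4-hydroxy-2-methoxyphenyl)-8-[(2R)-5-methyl-2-(prop-1-en-2-yl)hex-4-en-1-yl]-2,3-dihydro-4H-chromen-4-one | C=C(C)[C@H](CC=C(C)C)Cc1c(O)ccc2c1O[C@@H](c1ccc(O)cc1OC)CC2=O
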